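## Structural features

The target is a 2-aryl-2,3-dihydro-1-benzofuran neolignan. A syringyl ring (ring A, 4-hydroxy-3,5-dimethoxyphenyl) sits on C2 and a hydroxymethyl group on C3. The fused benzene ring (ring B) carries a methoxy group at C7 and an (E)-3-hydroxyprop-1-enyl chain at C5, para to the ring oxygen O1. C2 (S) and C3 (R) are the only stereocentres; they are adjacent, trans on the five-membered ring, and both benzylic. The fragile points are the C2–O1 benzylic ether, which lies para to the free ring A phenol and can open through a para-quinone methide under acid or strong base, the cinnamyl alcohol, which ionises easily in acid, and the two electron-rich arenes. The real difficulty is to form C2–C3 and C2–O1 with absolute and relative control, and then to finish without conditions that reopen the ring once the phenol is free. The key step uses the fact that C2 is bonded only to O1, C3, ring A and hydrogen, so it can arrive as a one-carbon benzylidene unit, while O1–C7a–C3a–C3 is the four-atom terminus of an ortho-quinone methide of ring B. A bromine at C5 is inert to that chemistry and holds the place of the side chain.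

## Logic of the disconnections

22 to 21: no skeletal bond is cut; only the O–Si bond of the C3 arm is made. The primary alcohol is masked because it has to pass through ylide, palladium and hydride chemistry. The forward step must cleave Si–O without generating a free phenoxide that could open the C2–O1 ether, so the fluoride has to be buffered.

21 to 20: two functional groups are taken back, the allylic alcohol to a methyl enoate and the ring A phenol to its pivalate. One hydride reagent can do both in the forward direction, which saves a step. The demand is clean 1,2-reduction of the conjugated ester with enough reagent to also cleave the hindered aryl ester.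

20 to 18 and 19: the C5–alkenyl carbon bond is cut. This removes the whole side chain in one stroke and leaves an aryl bromide, which is the simplest handle that survives the annulation. The forward coupling must set the E geometry and must not epimerise C2 or C3.

18 to 5 and 14: C2–C3 and O1–C2 are cut together, which opens the dihydrofuran ring and removes both stereocentres. The gain is the largest in the route: one fragment per aromatic ring, the ring B fragment racemic (its stereocentre becomes trigonal), and all chirality coming from a recoverable sulfide. The demand is heavy: the quinone methide must be trapped faster than it tautomerises, the ylide must add through one face, and the closure must give the trans ring.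

5 to 4, 3, 2 and 1: the benzylic C–S bond is cut back to a benzylic alcohol, the O–Si bond to a free primary alcohol, the two C–O bonds of the diol to an alkene, and the alkene to an aldehyde. Each cut is a standard operation on a bromo-salicylaldehyde that already has the full ring B substitution. The demands are selective silylation of the primary hydroxyl beside a phenol, and a sulfinate exchange that does not harm the silyl ether.

14 to 9 and 13, then 9 to 8, 7 and 6: the benzylic C–S bond of the sulfonium salt is cut, giving a benzyl bromide and the chiral sulfide. The bromide goes back through the alcohol to the aldehyde, and the pivalate to the free phenol. The pivalate is put on first so that ring A is never a free para-hydroxybenzyl electrophile. The twofold symmetry of 13 means alkylation can give only one sulfonium salt.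

13 to 11 and 10: both C–S bonds of the thiolane are cut, leading to an acyclic bis-sulfonate and then to the diol. Each C–S bond forms with inversion, so the diol must have the opposite descriptors to the sulfide. The demand is substitution over elimination at two secondary centres.

## Other disconnections considered

Alternative 1: The cut is the aryl–oxygen bond O1–C7a. Ring B would enter as a fluoroarene whose fluorine stands para to a formyl group. The open-chain (1S,2R) carbinol A2 would be deprotonated at its C2 hydroxyl, and the alkoxide would attack the fluorine-bearing carbon through a Meisenheimer-type adduct, giving the trans aldehyde A1 with both stereocentres untouched.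
- In favour: the ring closure is stereochemically neutral, so C2 and C3 can be set and checked beforehand by acyclic methods. No transient quinone methide and no stoichiometric chiral sulfide are needed. The C5 aldehyde that activates the substitution is also the handle for a two-carbon olefination, so no palladium step is needed. On these three points the alternative is the equal or the better of the chosen plan.
- Against: one para formyl group, opposed by an ortho methoxy donor, is a modest activator for fluoride displacement. The same alkoxide could add to the aldehyde, fragment in a retro-aldol sense, or epimerise the benzylic C3. The fluorinated ring B unit is not a commodity. The trityl and methoxymethyl groups must come off with acid in the presence of the para-oxygenated C2 ether.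
- Comparison: the substitution is mechanistically simpler than the ylide cascade. However, the chosen plan makes two skeletal bonds, the ring and both stereocentres in one step from two simple fragments, whereas A2 needs the complete C2–C3 pair built first (aldol-type construction, reduction, differential protection). The sequence should therefore be clearly longer.

Alternative 2: The cut removes C2–ring A and C3–C3a in one three-component operation. The ring A aryllithium A5 would add to the E-alkenyl boronate A4 to give an ate complex. The ring B triflate A6 would add oxidatively to zerovalent palladium generated from Pd(OAc)2 and a MandyPhos ligand. The arylpalladium would then induce a 1,2-shift of ring A from boron to C2 while palladium bonds to C3, and reductive elimination would form C3–C3a, giving boronic ester A3.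
- In favour: it is highly convergent, and absolute configuration is controlled by a catalyst and not a stoichiometric reagent, which is better than the chosen plan. Relative configuration follows from the alkene geometry, and the C–B bond can be oxidised to C–O with retention. In the number of skeletal bonds made in the key step (two) it is the equal.
- Against: A6 is electron-rich and ortho-substituted, and A4 is a 1,2-disubstituted alkenyl boronate with an allylic silyloxy group. Slow oxidative addition, direct Suzuki–Miyaura coupling and β-oxygen elimination from the C3–palladium intermediate are all plausible leaks. No ring is closed.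
- A structural point: in A3 the boron occupies the position that O1 must take. After oxidation, closure by displacing the carbinol with the ring B phenol would invert C2 and give the cis ring. The closure would therefore have to run through the ring A stabilised benzylic cation under thermodynamic control, and the C2 configuration set in the coupling is discarded.
- Comparison: after A3 there remain oxidation, unmasking of the ring B phenol, cyclisation, acetal hydrolysis, olefination, reduction and desilylation. The step count should exceed that of the chosen plan, although the fragments are simple.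

Alternative 3: The cut is C2–C3, made by inserting the ring B carbene carbon (C3) into the benzylic C–H bond of a syringylmethyl aryl ether. Diazo ester A8 would lose N2 on Rh2(DOSP)4 (whichever enantiomer the required sense dictates). The dirhodium carbene would insert into the ether C–H bond five atoms away, closing the dihydrofuran ring and giving ester A7.
- In favour: the ring, the C2–C3 bond and both stereocentres arise in one catalytic asymmetric step. The C–H bond is activated by the ether oxygen and the electron-rich ring. The C5 bromide allows the same side-chain chemistry. Catalytic enantiocontrol, and the chance to reduce the C3 ester and the later enoate in one hydride step, are points on which it is the equal or the better of the chosen plan.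
- Against: a diazo compound and a diazo-transfer reagent must be handled, which is the less safe option. Insertions of this kind often favour the cis 2-aryl-3-carboxylate A9 kinetically, so the trans ester may need base epimerisation at C3. That correction is available here because C3 is α to the ester and C2 is unaffected; the chosen plan has no such option, so this is a point in the alternative's favour. The ring B arylacetate needed for diazo transfer requires a one-carbon homologation, which lengthens the front end.
- A point on the descriptors: A7 written with the spatial arrangement of the target carries the descriptors (2S,3S), because the ester outranks C2. Only the labels differ from the target, not the shape.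
- Comparison: the step count would be similar to or slightly above the chosen plan, with more hazard and less certain diastereoselectivity, but without dependence on a stoichiometric chiral reagent.

Key step: step 11

Assumption 1: the sense of induction of 13 is assigned by analogy with benzylidene transfer from ylides of this sulfide family to aldehydes; if the opposite sense held, the mirror-image diol would be used in step 8.
Assumption 2: the C3 arm is carried as a tert-butyldiphenylsilyl ether, not a smaller silyl ether, because it must be installed beside a free phenol and survive the acidic sulfinate exchange.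
Assumption 3: p-toluenesulfinic acid, 19 and the alkenyl boronate of the step 12 fallback are taken as purchased.

## Steps

Step 1
Reactants: 1 5-bromo-2-hydroxy-3-methoxybenzaldehyde
Product: 2 4-bromo-2-ethenyl-6-methoxyphenol
Conditions: Ph3PCH3Br (2.5 equiv), KOtBu (2.4 equiv), THF, 0 °C to rt
Reagents that add atoms: methyltriphenylphosphonium bromide, C[P+](c1ccccc1)(c1ccccc1)c1ccccc1.[Br-]
Why: Wittig methylenation; one equivalent of base is consumed by the phenol and the excess ylide converts the aldehyde of the phenoxide into the styrene, while the aryl bromide is inert.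

Step 2
Reactants: 2 4-bromo-2-ethenyl-6-methoxyphenol
Product: 3 rac-1-(5-bromo-2-hydroxy-3-methoxyphenyl)ethane-1,2-diol
Conditions: OsO4 (2 mol%), NMO (1.5 equiv), acetone/H2O, rt
Reagents that add atoms: N-methylmorpholine N-oxide, C[N+]1([O-])CCOCC1; water, O
Why: Catalytic syn-dihydroxylation of a styrene, with OsO4 as oxygen carrier and the amine oxide as terminal oxidant; the new benzylic centre is deliberately left racemic because it is erased in step 11.

Step 3
Reactants: 3 rac-1-(5-bromo-2-hydroxy-3-methoxyphenyl)ethane-1,2-diol
Product: 4 rac-4-bromo-2-[2-(tert-butyldiphenylsilyloxy)-1-hydroxyethyl]-6-methoxyphenol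
Conditions: TBDPSCl (1.05 equiv), imidazole (2.2 equiv), DMF, 0 °C
Reagents that add atoms: tert-butyl(chloro)diphenylsilane, CC(C)(C)[Si](Cl)(c1ccccc1)c1ccccc1
Why: Silyl ether formation; the bulky chlorosilane should pick the unhindered primary hydroxyl over the secondary benzylic one and over the phenol, which is flanked by two ortho substituents and hydrogen-bonded to the methoxy group.

Step 4
Reactants: 4 rac-4-bromo-2-[2-(tert-butyldiphenylsilyloxy)-1-hydroxyethyl]-6-methoxyphenol
Product: 5 rac-4-bromo-2-[2-(tert-butyldiphenylsilyloxy)-1-(4-methylphenylsulfonyl)ethyl]-6-methoxyphenol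
Conditions: p-TolSO2H (1.5 equiv), CH2Cl2, rt
Reagents that add atoms: p-toluenesulfinic acid, Cc1ccc(S(=O)O)cc1
Why: Acid-promoted loss of water from the ortho-hydroxybenzyl alcohol gives a quinone methide or benzylic cation that the sulfinate captures at sulfur, the standard access to 2-(1-sulfonylalkyl)phenols; the silyl ether should tolerate the weak acid, and the sulfone centre remains racemic.

Step 5
Reactants: 6 4-hydroxy-3,5-dimethoxybenzaldehyde (syringaldehyde)
Product: 7 4-formyl-2,6-dimethoxyphenyl pivalate
Conditions: PivCl (1.2 equiv), Et3N, DMAP (cat.), CH2Cl2, 0 °C to rt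
Reagents that add atoms: pivaloyl chloride, CC(C)(C)C(Cl)=O
Why: Acylation of the phenol under nucleophilic catalysis; the pivalate lowers the donor strength of ring A and is hindered enough to last until step 13.

Step 6
Reactants: 7 4-formyl-2,6-dimethoxyphenyl pivalate
Product: 8 4-(hydroxymethyl)-2,6-dimethoxyphenyl pivalate
Conditions: NaBH4, THF/MeOH, 0 °C
Reagents that add atoms: none
Why: Chemoselective borohydride reduction of the aldehyde; the hindered aryl pivalate should not be touched at 0 °C.

Step 7
Reactants: 8 4-(hydroxymethyl)-2,6-dimethoxyphenyl pivalate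
Product: 9 4-(bromomethyl)-2,6-dimethoxyphenyl pivalate
Conditions: PBr3 (0.4 equiv), CH2Cl2, 0 °C
Reagents that add atoms: phosphorus tribromide, BrP(Br)Br
Why: Conversion of a benzylic alcohol into the bromide through a phosphite ester and SN2 attack of bromide; the ester is stable to the HBr formed.

Step 8
Reactants: 10 (2R,5R)-hexane-2,5-diol
Product: 11 (2R,5R)-hexane-2,5-diyl dimethanesulfonate
Conditions: MsCl (2.4 equiv), Et3N (3 equiv), CH2Cl2, 0 °C
Reagents that add atoms: methanesulfonyl chloride, CS(Cl)(=O)=O
Why: O-sulfonylation; no bond to either stereocentre is broken, so the (2R,5R) configuration is retained.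

Step 9
Reactants: 11 (2R,5R)-hexane-2,5-diyl dimethanesulfonate
Product: 13 (2S,5S)-2,5-dimethylthiolane, via mesyloxy thiolate 12 (not isolated)
Conditions: Na2S·9H2O (1.2 equiv), DMSO, rt to 40 °C; distillation
Reagents that add atoms: sodium sulfide, [Na+].[Na+].[S-2]
Why: Double SN2 displacement, intermolecular then 5-exo-tet; each C–S bond forms with inversion, so the (2R,5R) bis-sulfonate gives the (2S,5S) sulfide.

Step 10
Reactants: 9 4-(bromomethyl)-2,6-dimethoxyphenyl pivalate; 13 (2S,5S)-2,5-dimethylthiolane
Product: 14 (2S,5S)-1-(3,5-dimethoxy-4-pivaloyloxybenzyl)-2,5-dimethylthiolanium tetrafluoroborate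
Conditions: AgBF4 (1.0 equiv), 13 (1.5 equiv), CH2Cl2, 0 °C to rt, dark; filter, precipitate with Et2O
Reagents that add atoms: silver tetrafluoroborate (supplies the counter-ion), [Ag+].F[B-](F)(F)F
Why: S-alkylation of the sulfide with silver-assisted removal of bromide; the two sulfur lone pairs are equivalent by symmetry so only one salt can form, and the non-nucleophilic counter-ion prevents dealkylation.

Step 11
Reactants: 5 rac-4-bromo-2-[2-(tert-butyldiphenylsilyloxy)-1-(4-methylphenylsulfonyl)ethyl]-6-methoxyphenol; 14 (2S,5S)-1-(3,5-dimethoxy-4-pivaloyloxybenzyl)-2,5-dimethylthiolanium tetrafluoroborate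
Product: 18 4-[(2S,3R)-5-bromo-3-(tert-butyldiphenylsilyloxymethyl)-7-methoxy-2,3-dihydro-1-benzofuran-2-yl]-2,6-dimethoxyphenyl pivalate, via ortho-quinone methide 15 (not isolated), via sulfonium ylide 16 (not isolated), via phenoxide betaine 17 (not isolated)
Conditions: 14 (1.3 equiv), Cs2CO3 (3 equiv), 4 Å MS, CH2Cl2/MeCN, −20 °C; slow addition of 5; then 0 °C
Reagents that add atoms: none
Why: This is the formal [4+1] annulation of an in situ ortho-quinone methide with a sulfonium ylide, a known route from 2-(1-sulfonylalkyl)phenols to trans-2,3-dihydrobenzofurans, run here with a benzylide on a twofold-symmetric chiral thiolane of the kind used for asymmetric benzylidene transfer to aldehydes. Cs2CO3 deprotonates the phenol of 5, the phenoxide expels p-toluenesulfinate to give quinone methide 15 (the racemic sulfone centre becomes trigonal), and the same base reversibly converts 14 into ylide 16. The ylide carbon adds to the exocyclic methide carbon (C2–C3), restoring the aromaticity of ring B and giving betaine 17, whose phenoxide then displaces the neutral thiolane at the benzylic carbon in a 5-exo-tet closure (O1–C2) with inversion, forming the dihydrofuran ring. C2 is controlled by the thiolane, whose flanking methyl groups should screen one face of the ylide carbon, followed by the stereospecific invertive closure, and the (2S,5S) sulfide is chosen for (2S) by analogy with the sense of benzylidene transfer to aldehydes. C3 is set in the same C–C bond-forming event by the approach in which the ring A aryl group and the silyloxymethyl arm avoid each other, and this betaine is the one that closes to the trans ring. The step needs conjugate addition to outrun tautomerisation of 15 to a vinyl phenol and its dimerisation, which slow addition of 5 to an excess of cold 14 and base is meant to secure. It also needs 14 neither to ionise nor to lose its ester, which the pivalate-capped ring A and the dry, non-nucleophilic carbonate should secure.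

Step 12
Reactants: 18 4-[(2S,3R)-5-bromo-3-(tert-butyldiphenylsilyloxymethyl)-7-methoxy-2,3-dihydro-1-benzofuran-2-yl]-2,6-dimethoxyphenyl pivalate; 19 methyl acrylate
Product: 20 methyl (E)-3-[(2S,3R)-3-(tert-butyldiphenylsilyloxymethyl)-2-(3,5-dimethoxy-4-pivaloyloxyphenyl)-7-methoxy-2,3-dihydro-1-benzofuran-5-yl]prop-2-enoate
Conditions: Pd(OAc)2 (5 mol%), P(o-tol)3 (12 mol%), Et3N (3 equiv), 19 (3 equiv), DMF, 100 °C
Reagents that add atoms: none
Why: Mizoroki–Heck reaction; zerovalent palladium formed in situ inserts into C5–Br, syn-carbopalladation of the acrylate and syn-β-hydride elimination give the E enoate, and the amine base cannot epimerise C2 or C3 or cleave the silyl ether or pivalate.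

Step 13
Reactants: 20 methyl (E)-3-[(2S,3R)-3-(tert-butyldiphenylsilyloxymethyl)-2-(3,5-dimethoxy-4-pivaloyloxyphenyl)-7-methoxy-2,3-dihydro-1-benzofuran-5-yl]prop-2-enoate
Product: 21 4-[(2S,3R)-3-(tert-butyldiphenylsilyloxymethyl)-5-[(E)-3-hydroxyprop-1-enyl]-7-methoxy-2,3-dihydro-1-benzofuran-2-yl]-2,6-dimethoxyphenol
Conditions: iBu2AlH (6 equiv), CH2Cl2, −78 to 0 °C; aq. potassium sodium tartrate (KNaC4H4O6)
Reagents that add atoms: none
Why: 1,2-Hydride reduction of the conjugated ester to the allylic alcohol, with reductive cleavage of the aryl pivalate by the same reagent; the silyl ether, the alkene geometry and both stereocentres are untouched at low temperature.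

Step 14
Reactants: 21 4-[(2S,3R)-3-(tert-butyldiphenylsilyloxymethyl)-5-[(E)-3-hydroxyprop-1-enyl]-7-methoxy-2,3-dihydro-1-benzofuran-2-yl]-2,6-dimethoxyphenol
Product: 22 4-[(2S,3R)-3-(hydroxymethyl)-5-[(E)-3-hydroxyprop-1-enyl]-7-methoxy-2,3-dihydro-1-benzofuran-2-yl]-2,6-dimethoxyphenol
Conditions: TBAF (2 equiv), AcOH (2 equiv), THF, rt
Reagents that add atoms: none
Why: Fluoride-mediated cleavage of the Si–O bond; buffering with acetic acid keeps the ring A phenol protonated so that the C2–O1 ether is not opened through a para-quinone methide.

## Compound list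

1 | 5-bromo-2-hydroxy-3-methoxybenzaldehyde | COc1cc(Br)cc(C=O)c1O | starting material
2 | 4-bromo-2-ethenyl-6-methoxyphenol | COc1cc(Br)cc(C=C)c1O | intermediate
3 | rac-1-(5-bromo-2-hydroxy-3-methoxyphenyl)ethane-1,2-diol | COc1cc(Br)cc(C(O)CO)c1O | intermediate
4 | rac-4-bromo-2-[2-(tert-butyldiphenylsilyloxy)-1-hydroxyethyl]-6-methoxyphenol | COc1cc(Br)cc(C(O)CO[Si](c2ccccc2)(c2ccccc2)C(C)(C)C)c1O | intermediate
5 | rac-4-bromo-2-[2-(tert-butyldiphenylsilyloxy)-1-(4-methylphenylsulfonyl)ethyl]-6-methoxyphenol | COc1cc(Br)cc(C(CO[Si](c2ccccc2)(c2ccccc2)C(C)(C)C)S(=O)(=O)c2ccc(C)cc2)c1O | intermediate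
6 | 4-hydroxy-3,5-dimethoxybenzaldehyde (syringaldehyde) | COc1cc(C=O)cc(OC)c1O | starting material
7 | 4-formyl-2,6-dimethoxyphenyl pivalate | COc1cc(C=O)cc(OC)c1OC(=O)C(C)(C)C | intermediate
8 | 4-(hydroxymethyl)-2,6-dimethoxyphenyl pivalate | COc1cc(CO)cc(OC)c1OC(=O)C(C)(C)C | intermediate
9 | 4-(bromomethyl)-2,6-dimethoxyphenyl pivalate | COc1cc(CBr)cc(OC)c1OC(=O)C(C)(C)C | intermediate
10 | (2R,5R)-hexane-2,5-diol | C[C@@H](O)CC[C@@H](C)O | starting material
11 | (2R,5R)-hexane-2,5-diyl dimethanesulfonate | C[C@@H](OS(C)(=O)=O)CC[C@@H](C)OS(C)(=O)=O | intermediate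
12 | sodium (2S,5R)-5-(methylsulfonyloxy)hexane-2-thiolate (not isolated) | C[C@H]([S-])CC[C@@H](C)OS(C)(=O)=O.[Na+] | intermediate
13 | (2S,5S)-2,5-dimethylthiolane | C[C@H]1CC[C@H](C)S1 | intermediate
14 | (2S,5S)-1-(3,5-dimethoxy-4-pivaloyloxybenzyl)-2,5-dimethylthiolanium tetrafluoroborate | C[C@H]1CC[C@H](C)[S+]1Cc1cc(OC)c(OC(=O)C(C)(C)C)c(OC)c1.F[B-](F)(F)F | intermediate
15 | (E)-4-bromo-6-[2-(tert-butyldiphenylsilyloxy)ethylidene]-2-methoxycyclohexa-2,4-dien-1-one (not isolated) | COC1=CC(Br)=C/C(=C\CO[Si](c2ccccc2)(c2ccccc2)C(C)(C)C)C1=O | intermediate
16 | (2S,5S)-2,5-dimethylthiolanium (3,5-dimethoxy-4-pivaloyloxyphenyl)methylide (not isolated) | C[C@H]1CC[C@H](C)[S+]1[CH-]c1cc(OC)c(OC(=O)C(C)(C)C)c(OC)c1 | intermediate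
17 | (2S,5S)-1-[(1R,2R)-2-(5-bromo-3-methoxy-2-oxidophenyl)-3-(tert-butyldiphenylsilyloxy)-1-(3,5-dimethoxy-4-pivaloyloxyphenyl)propyl]-2,5-dimethylthiolanium, zwitterion (not isolated) | COc1cc([C@H]([S+]2[C@@H](C)CC[C@@H]2C)[C@@H](CO[Si](c2ccccc2)(c2ccccc2)C(C)(C)C)c2cc(Br)cc(OC)c2[O-])cc(OC)c1OC(=O)C(C)(C)C | intermediate
18 | 4-[(2S,3R)-5-bromo-3-(tert-butyldiphenylsilyloxymethyl)-7-methoxy-2,3-dihydro-1-benzofuran-2-yl]-2,6-dimethoxyphenyl pivalate | COc1cc([C@H]2Oc3c(OC)cc(Br)cc3[C@@H]2CO[Si](c2ccccc2)(c2ccccc2)C(C)(C)C)cc(OC)c1OC(=O)C(C)(C)C | intermediate
19 | methyl acrylate | C=CC(=O)OC | starting material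
20 | methyl (E)-3-[(2S,3R)-3-(tert-butyldiphenylsilyloxymethyl)-2-(3,5-dimethoxy-4-pivaloyloxyphenyl)-7-methoxy-2,3-dihydro-1-benzofuran-5-yl]prop-2-enoate | COc1cc([C@H]2Oc3c(OC)cc(/C=C/C(=O)OC)cc3[C@@H]2CO[Si](c2ccccc2)(c2ccccc2)C(C)(C)C)cc(OC)c1OC(=O)C(C)(C)C | intermediate
21 | 4-[(2S,3R)-3-(tert-butyldiphenylsilyloxymethyl)-5-[(E)-3-hydroxyprop-1-enyl]-7-methoxy-2,3-dihydro-1-benzofuran-2-yl]-2,6-dimethoxyphenol | COc1cc([C@H]2Oc3c(OC)cc(/C=C/CO)cc3[C@@H]2CO[Si](c2ccccc2)(c2ccccc2)C(C)(C)C)cc(OC)c1O | intermediate
22 | 4-[(2S,3R)-3-(hydroxymethyl)-5-[(E)-3-hydroxyprop-1-enyl]-7-methoxy-2,3-dihydro-1-benzofuran-2-yl]-2,6-dimethoxyphenol | COc1cc([C@H]2Oc3c(OC)cc(/C=C/CO)cc3[C@@H]2CO)cc(OC)c1O | target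

## Step count and least certain steps

Total step count: 14. Longest linear sequence: 8 steps (steps 1–4 and 11–14 from 1; the ring A branch through steps 5–7, 10 and 11–14 is equally long).

Step 11 (key step). The most likely failure is incomplete transfer of chirality together with leakage to the cis ring. A monocyclic thiolane gives only moderate conformational bias to the ylide. Reversible deprotonation next to sulfur in the betaine can equilibrate C2 before closure, which would turn a minor betaine into the enantiomeric trans product. On the reactivity side, the quinone methide may tautomerise faster than it is trapped, since its methide carbon carries an alkyl-type arm. Fallback (sets out from 9 and 5, returns at 18): 9 would alkylate achiral thiolane with AgBF4 to give 1-(3,5-dimethoxy-4-pivaloyloxybenzyl)thiolanium tetrafluoroborate F1. The same carbonate-mediated annulation with 5 would give the racemic trans dihydrobenzofuran F2, which would be resolved by preparative chromatography on a chiral stationary phase to return 18.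

Step 4. The benzylic cation or quinone methide formed under acid may lose the silyl ether, or shed a proton towards an enol ether that closes to a benzofuran, before the sulfinate adds. The β-oxygen also slows the ionisation, so longer exposure to acid is needed. Fallback (sets out from 3, returns at 5): the sulfinate exchange would be run on the unprotected triol 3 under aqueous conditions (p-TolSO2Na, HCO2H/H2O, rt) to give the hydroxy sulfone rac-4-bromo-2-[2-hydroxy-1-(4-methylphenylsulfonyl)ethyl]-6-methoxyphenol F3. Its primary hydroxyl would then be silylated (TBDPSCl, imidazole, CH2Cl2, 0 °C) to give 5.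

Step 3. Competitive silylation of the phenol would give mixtures of mono- and bis-silyl ethers. Fallback (sets out from 3, returns at 4): silylation would be driven to completion at both the primary hydroxyl and the phenol (TBDPSCl 2.3 equiv, imidazole, DMF, rt) to give the bis-silyl ether rac-1-[5-bromo-2-(tert-butyldiphenylsilyloxy)-3-methoxyphenyl]-2-(tert-butyldiphenylsilyloxy)ethanol F4. The much more labile aryl silyl ether would then be cleaved selectively (K2CO3, MeOH, 0 °C) to give 4.

Step 12. Oxidative addition into the electron-rich, para-oxygenated aryl bromide may be slow at the temperature the Heck cycle needs, with catalyst decay and reductive debromination competing. Fallback (sets out from 18, returns at 22): Suzuki–Miyaura coupling of 18 with purchased (E)-tert-butyldimethyl{[3-(4,4,5,5-tetramethyl-1,3,2-dioxaborolan-2-yl)prop-2-en-1-yl]oxy}silane (Pd(OAc)2, SPhos, K3PO4, THF/H2O, 50 °C) would give the allyl silyl ether pivalate F5. iBu2AlH would cleave the pivalate to give the bis-silyl ether phenol F6, and buffered TBAF would remove both silyl groups to give 22.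

Step 14. Once the ring A phenol is free, basic fluoride may open the C2–O1 ether through a para-quinone methide, which would epimerise C2 or lead to fragmentation. Fallback (sets out from 20, returns at 22): the silyl ether would be removed first, while the phenol is still an ester (HF·pyridine, THF/pyridine, 0 °C to rt), to give the hydroxy enoate pivalate F7. The iBu2AlH reduction and pivalate cleavage would then be the last step, run cold with a neutral tartrate work-up, to give 22.

## Further compounds

F1 | step 11 | 1-(3,5-dimethoxy-4-pivaloyloxybenzyl)thiolanium tetrafluoroborate | COc1cc(C[S+]2CCCC2)cc(OC)c1OC(=O)C(C)(C)C.F[B-](F)(F)F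
F2 | step 11 | racemic trans 4-[5-bromo-3-(tert-butyldiphenylsilyloxymethyl)-7-methoxy-2,3-dihydro-1-benzofuran-2-yl]-2,6-dimethoxyphenyl pivalate, (2S,3R) and (2R,3S) | COc1cc([C@H]2Oc3c(OC)cc(Br)cc3[C@@H]2CO[Si](c2ccccc2)(c2ccccc2)C(C)(C)C)cc(OC)c1OC(=O)C(C)(C)C.COc1cc([C@@H]2Oc3c(OC)cc(Br)cc3[C@H]2CO[Si](c2ccccc2)(c2ccccc2)C(C)(C)C)cc(OC)c1OC(=O)C(C)(C)C
F3 | step 4 | rac-4-bromo-2-[2-hydroxy-1-(4-methylphenylsulfonyl)ethyl]-6-methoxyphenol | COc1cc(Br)cc(C(CO)S(=O)(=O)c2ccc(C)cc2)c1O
F4 | step 3 | rac-1-[5-bromo-2-(tert-butyldiphenylsilyloxy)-3-methoxyphenyl]-2-(tert-butyldiphenylsilyloxy)ethanol | COc1cc(Br)cc(C(O)CO[Si](c2ccccc2)(c2ccccc2)C(C)(C)C)c1O[Si](c1ccccc1)(c1ccccc1)C(C)(C)C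
F5 | step 12 | 4-[(2S,3R)-5-[(E)-3-(tert-butyldimethylsilyloxy)prop-1-enyl]-3-(tert-butyldiphenylsilyloxymethyl)-7-methoxy-2,3-dihydro-1-benzofuran-2-yl]-2,6-dimethoxyphenyl pivalate | COc1cc([C@H]2Oc3c(OC)cc(/C=C/CO[Si](C)(C)C(C)(C)C)cc3[C@@H]2CO[Si](c2ccccc2)(c2ccccc2)C(C)(C)C)cc(OC)c1OC(=O)C(C)(C)C
F6 | step 12 | 4-[(2S,3R)-5-[(E)-3-(tert-butyldimethylsilyloxy)prop-1-enyl]-3-(tert-butyldiphenylsilyloxymethyl)-7-methoxy-2,3-dihydro-1-benzofuran-2-yl]-2,6-dimethoxyphenol | COc1cc([C@H]2Oc3c(OC)cc(/C=C/CO[Si](C)(C)C(C)(C)C)cc3[C@@H]2CO[Si](c2ccccc2)(c2ccccc2)C(C)(C)C)cc(OC)c1O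
F7 | step 14 | methyl (E)-3-[(2S,3R)-2-(3,5-dimethoxy-4-pivaloyloxyphenyl)-3-(hydroxymethyl)-7-methoxy-2,3-dihydro-1-benzofuran-5-yl]prop-2-enoate | COc1cc([C@H]2Oc3c(OC)cc(/C=C/C(=O)OC)cc3[C@@H]2CO)cc(OC)c1OC(=O)C(C)(C)C
A1 | alternative 1 | (2S,3R)-2-[3,5-dimethoxy-4-(methoxymethoxy)phenyl]-7-methoxy-3-(trityloxymethyl)-2,3-dihydro-1-benzofuran-5-carbaldehyde | COc1cc([C@H]2Oc3c(OC)cc(C=O)cc3[C@@H]2COC(c2ccccc2)(c2ccccc2)c2ccccc2)cc(OC)c1OCOC
A2 | alternative 1 | 4-fluoro-3-[(1R,2S)-2-hydroxy-2-[3,5-dimethoxy-4-(methoxymethoxy)phenyl]-1-(trityloxymethyl)ethyl]-5-methoxybenzaldehyde, the (1S,2R) carbinol in propanol numbering | COc1cc([C@@H](O)[C@@H](COC(c2ccccc2)(c2ccccc2)c2ccccc2)c2cc(C=O)cc(OC)c2F)cc(OC)c1OCOC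
A3 | alternative 2 | syn 1,2-diaryl-3-(tert-butyldimethylsilyloxy)propyl boronic mac ester | CC(C)(C)[Si](C)(C)OC[C@@H](c1cc(C2OCCO2)cc(OC)c1OCOC)[C@H](B1O[C@]2(C)c3cccc4cccc(c34)[C@]2(C)O1)c1cc(OC)c(OCOC)c(OC)c1
A4 | alternative 2 | (E)-3-(tert-butyldimethylsilyloxy)prop-1-enyl boronic mac ester | CC(C)(C)[Si](C)(C)OC/C=C/B1O[C@]2(C)c3cccc4cccc(c34)[C@]2(C)O1
A5 | alternative 2 | [3,5-dimethoxy-4-(methoxymethoxy)phenyl]lithium | [Li]c1cc(OC)c(OCOC)c(OC)c1
A6 | alternative 2 | 5-(1,3-dioxolan-2-yl)-3-methoxy-2-(methoxymethoxy)phenyl trifluoromethanesulfonate | COCOc1c(OC)cc(C2OCCO2)cc1OS(=O)(=O)C(F)(F)F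
A7 | alternative 3 | methyl (2S,3S)-5-bromo-2-[4-(tert-butyldimethylsilyloxy)-3,5-dimethoxyphenyl]-7-methoxy-2,3-dihydro-1-benzofuran-3-carboxylate (trans) | COc1cc([C@H]2Oc3c(OC)cc(Br)cc3[C@@H]2C(=O)OC)cc(OC)c1O[Si](C)(C)C(C)(C)C
A8 | alternative 3 | methyl 2-[5-bromo-2-{[4-(tert-butyldimethylsilyloxy)-3,5-dimethoxyphenyl]methoxy}-3-methoxyphenyl]-2-diazoacetate | COC(=O)C(=[N+]=[N-])c1cc(Br)cc(OC)c1OCc1cc(OC)c(O[Si](C)(C)C(C)(C)C)c(OC)c1
A9 | alternative 3 | methyl (2S,3R)-5-bromo-2-[4-(tert-butyldimethylsilyloxy)-3,5-dimethoxyphenyl]-7-methoxy-2,3-dihydro-1-benzofuran-3-carboxylate (cis) | COc1cc([C@H]2Oc3c(OC)cc(Br)cc3[C@H]2C(=O)OC)cc(OC)c1O[Si](C)(C)C(C)(C)C
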